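**Plan**
- Cuts: the oxolane (O1; C2 and C5 carry 4-hydroxyphenyl rings, C3 the benzofuran-4-yl group, C4 the resorcinol ring) is opened at C3–C4 and at O1–C5. This releases a resveratrol unit and leaves O1–C2–C3 on a bis(dihydrobenzofuran) aryl fragment. Each dihydrobenzofuran is cut at C2–C3, and the two are separated at the diaryl carbon C3 of the 6-oxygenated ring.
- Forward order: 7-oxygenated dihydrobenzofuran (steps 1–5), central resorcinol ring and second dihydrobenzofuran (6–12), two-carbon aryl carbinol chain (13–15), silicon tether to 4'-O-benzylresveratrol (16–17), oxolane in one radical–polar cascade (18), debenzylation (19).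
- Enabling feature: the phenyl ring on oxolane C5 is para-oxygenated, so a radical at C5 is easily oxidized to a stabilized benzylic cation on which the oxygen at C2 can close. The resorcinol ring on C4 offers a meta-hydroxyl from which one silicon atom reaches the C2 oxygen, which turns the C3–C4 bond formation into a ring closure.
- Stereochemistry: C3 of each dihydrobenzofuran from chiral dirhodium catalysts, C2 of each by acid equilibration to trans; oxolane C2 by asymmetric transfer hydrogenation; oxolane C3, C4 and C5 from C2 in the key step.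

Key step: step 18

Remark: the sense of induction of the dirhodium catalyst of step 5 is assigned by analogy with related donor/donor carbene insertions; should it be the reverse, Rh2(S-PTAD)4 is used in that step. For step 11, the catalyst enantiomer that leads to the drawn configuration is assigned by a test reaction.

Abbreviation used in names: Q = the (2S,3S)-6-(benzyloxy)-2-[4-(benzyloxy)phenyl]-3-{(2R,3R)-7-(benzyloxy)-2-[4-(benzyloxy)phenyl]-3-[3,5-bis(benzyloxy)phenyl]-2,3-dihydro-1-benzofuran-5-yl}-2,3-dihydro-1-benzofuran-4-yl group (compound 21 with the point of attachment in place of bromine).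

Step 1
Reactants: 1 5-bromo-2,3-dihydroxybenzaldehyde
Product: 2 3-(benzyloxy)-5-bromo-2-hydroxybenzaldehyde
Conditions: NaH (2.1 equiv), BnBr (1.0 equiv), DMSO, rt; aq. HCl work-up
Reagents that add atoms: benzyl bromide, BrCc1ccccc1
Why: Williamson etherification of the dianion, which should be alkylated at the more nucleophilic 3-oxide because the 2-oxide is conjugated and chelated to the formyl group.

Step 2
Reactants: 2 3-(benzyloxy)-5-bromo-2-hydroxybenzaldehyde; 3 1-(benzyloxy)-4-(chloromethyl)benzene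
Product: 4 3-(benzyloxy)-2-{[4-(benzyloxy)phenyl]methoxy}-5-bromobenzaldehyde
Conditions: K2CO3, KI (cat.), DMF, 60 °C
Reagents that add atoms: none
Why: Williamson etherification of the remaining phenol installs the benzylic CH2 that later becomes C2 of the first dihydrobenzofuran together with its 4-benzyloxyphenyl group.

Step 3
Reactants: 5 1,3-bis(benzyloxy)-5-bromobenzene; 4 3-(benzyloxy)-2-{[4-(benzyloxy)phenyl]methoxy}-5-bromobenzaldehyde
Product: 8 [3,5-bis(benzyloxy)phenyl](3-(benzyloxy)-2-{[4-(benzyloxy)phenyl]methoxy}-5-bromophenyl)methanone, via arylmagnesium bromide 6 (not isolated), via bromomagnesium diarylmethanolate 7 (not isolated)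
Conditions: Mg, LiCl, THF, rt; then 4, 0 °C; then PhCHO (2 equiv), rt
Reagents that add atoms: none
Why: Grignard addition to the aldehyde followed in the same flask by magnesium Oppenauer oxidation of the alkoxide (benzaldehyde as hydride acceptor) should give the diaryl ketone, the aryl bromide of 4 being inert to the Grignard reagent at 0 °C.

Step 4
Reactants: 8 diaryl ketone of step 3
Product: 9 hydrazone of 8, [3,5-bis(benzyloxy)phenyl](3-(benzyloxy)-2-{[4-(benzyloxy)phenyl]methoxy}-5-bromophenyl)methanone hydrazone (E/Z mixture)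
Conditions: N2H4·H2O (10 equiv), AcOH (cat.), EtOH, 80 °C
Reagents that add atoms: hydrazine (as hydrate), NN
Why: Hydrazone condensation of a diaryl ketone, which tolerates the aryl bromide and the benzyl ethers.

Step 5
Reactants: 9 hydrazone of 8
Product: 11 (2S,3R)-7-(benzyloxy)-2-[4-(benzyloxy)phenyl]-3-[3,5-bis(benzyloxy)phenyl]-5-bromo-2,3-dihydro-1-benzofuran (2,3-cis), via diaryldiazomethane 10 (not isolated)
Conditions: MnO2, CH2Cl2, rt, filtration; then Rh2(R-PTAD)4 (1 mol %), CH2Cl2, 0 °C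
Reagents that add atoms: none
Why: Oxidation gives the diaryldiazomethane, whose donor/donor rhodium carbene should undergo enantioselective intramolecular 1,5-C–H insertion into the benzylic ether CH2, the chiral carboxylate ligands fixing C3 as R and the concerted insertion placing the two aryl groups cis (C2 S).

Step 6
Reactants: 5 1,3-bis(benzyloxy)-5-bromobenzene
Product: 12 2,4-bis(benzyloxy)-6-bromobenzaldehyde
Conditions: POCl3, DMF, 0 to 70 °C; then aq. NaOAc
Reagents that add atoms: N,N-dimethylformamide, CN(C)C=O; water, O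
Why: Vilsmeier–Haack formylation at the ring position ortho to one and para to the other benzyloxy group, which is less hindered than the position between the two ethers.

Step 7
Reactants: 12 2,4-bis(benzyloxy)-6-bromobenzaldehyde
Product: 13 4-(benzyloxy)-2-bromo-6-hydroxybenzaldehyde
Conditions: MgBr2·OEt2 (1.5 equiv), toluene/Et2O, 80 °C; aq. HCl work-up
Reagents that add atoms: none
Why: Chelation of magnesium between the formyl oxygen and the ortho ether oxygen should direct bromide-mediated debenzylation to the ortho benzyl ether only.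

Step 8
Reactants: 13 4-(benzyloxy)-2-bromo-6-hydroxybenzaldehyde; 3 1-(benzyloxy)-4-(chloromethyl)benzene
Product: 14 4-(benzyloxy)-2-{[4-(benzyloxy)phenyl]methoxy}-6-bromobenzaldehyde
Conditions: K2CO3, KI (cat.), DMF, 60 °C
Reagents that add atoms: none
Why: Williamson etherification of the hydrogen-bonded ortho phenol introduces the CH2 and aryl group that become C2 of the second dihydrobenzofuran.

Step 9
Reactants: 11 cis-5-bromo-dihydrobenzofuran of step 5; 14 4-(benzyloxy)-2-{[4-(benzyloxy)phenyl]methoxy}-6-bromobenzaldehyde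
Product: 17 (4-(benzyloxy)-2-{[4-(benzyloxy)phenyl]methoxy}-6-bromophenyl){(2S,3R)-7-(benzyloxy)-2-[4-(benzyloxy)phenyl]-3-[3,5-bis(benzyloxy)phenyl]-2,3-dihydro-1-benzofuran-5-yl}methanone, via benzofuranylmagnesium bromide 15 (not isolated), via bromomagnesium diarylmethanolate 16 (not isolated)
Conditions: Mg, LiCl, THF, rt; solution transferred to 14, −20 °C; then PhCHO (2 equiv), rt
Reagents that add atoms: none
Why: Grignard addition to the hindered aldehyde and magnesium Oppenauer oxidation in one flask should join the two ring systems as a diaryl ketone without touching the existing stereocenters.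

Step 10
Reactants: 17 diaryl ketone of step 9
Product: 18 hydrazone of 17 (E/Z mixture)
Conditions: N2H4·H2O (20 equiv), AcOH (cat.), n-BuOH, 110 °C
Reagents that add atoms: hydrazine (as hydrate), NN
Why: Hydrazone condensation, run under forcing conditions because the ketone carries two ortho substituents on one ring.

Step 11
Reactants: 18 hydrazone of 17
Product: 20 (2R,3S)-6-(benzyloxy)-2-[4-(benzyloxy)phenyl]-4-bromo-3-{(2S,3R)-7-(benzyloxy)-2-[4-(benzyloxy)phenyl]-3-[3,5-bis(benzyloxy)phenyl]-2,3-dihydro-1-benzofuran-5-yl}-2,3-dihydro-1-benzofuran (both rings 2,3-cis), via diaryldiazomethane 19 (not isolated)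
Conditions: MnO2, CH2Cl2, rt, filtration; then enantiopure Rh2(PTAD)4 (2 mol %), CH2Cl2, 0 °C to rt
Reagents that add atoms: none
Why: A second donor/donor rhodium carbene 1,5-C–H insertion, run with the enantiomer of the catalyst that gives 20, should set the new C3 as S with the aryl groups cis (C2 R).

Step 12
Reactants: 20 cis,cis-bis(dihydrobenzofuran) bromide
Product: 21 (2S,3S)-6-(benzyloxy)-2-[4-(benzyloxy)phenyl]-4-bromo-3-{(2R,3R)-7-(benzyloxy)-2-[4-(benzyloxy)phenyl]-3-[3,5-bis(benzyloxy)phenyl]-2,3-dihydro-1-benzofuran-5-yl}-2,3-dihydro-1-benzofuran (both rings 2,3-trans; Q–Br)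
Conditions: TFA (5 equiv), CH2Cl2, 0 °C to rt
Reagents that add atoms: none
Why: Acid-mediated epimerization, in which each benzylic C2–O bond ionizes reversibly to a 4-benzyloxybenzyl cation and recloses to the thermodynamically favored 2,3-trans ring while the non-ionizable C3 centers keep their configuration.

Step 13
Reactants: 21 Q–Br; 22 1-[4-(benzyloxy)phenyl]ethan-1-one
Product: 23 1-[4-(benzyloxy)phenyl]-2-Q-ethan-1-one
Conditions: Pd2(dba)3 (2.5 mol %), XPhos (10 mol %), K3PO4, toluene, 90 °C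
Reagents that add atoms: none
Why: Palladium-catalyzed α-arylation of the methyl ketone enolate (Buchwald–Hartwig type), for which the bulky biaryl phosphine suits the hindered electron-rich aryl bromide and the bulk of Q should stop the reaction at monoarylation.

Step 14
Reactants: 23 1-[4-(benzyloxy)phenyl]-2-Q-ethan-1-one
Product: 25 1-[4-(benzyloxy)phenyl]-2-bromo-2-Q-ethan-1-one (both epimers at the bromine-bearing carbon), via lithium enolate 24 (not isolated)
Conditions: LiN(SiMe3)2, THF, −78 °C; then NBS, −78 °C; aq. NH4Cl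
Reagents that add atoms: N-bromosuccinimide, BrN1C(=O)CCC1=O
Why: Enolate bromination at the only enolizable position, the cold enolate reacting with NBS far faster than the electron-rich arenes, and the new center forming as a mixture that is erased later.

Step 15
Reactants: 25 α-bromo ketone
Product: 26 (1S)-1-[4-(benzyloxy)phenyl]-2-bromo-2-Q-ethan-1-ol (both epimers at the bromine-bearing carbon)
Conditions: RuCl[(R,R)-TsDPEN](p-cymene) (2 mol %), HCO2H/Et3N (5:2), EtOAc, 0 °C to rt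
Reagents that add atoms: none
Why: Noyori–Ikariya asymmetric transfer hydrogenation of an α-halo aryl ketone, in which the CH/π contact between the η6-arene of the catalyst and the aryl ring on the carbonyl selects the face, so that the (R,R)-ligand should give the (S)-carbinol for either configuration of the neighboring carbon.

Step 16
Reactants: 27 5-iodobenzene-1,3-diol; 28 1-(benzyloxy)-4-ethenylbenzene
Product: 29 5-{(E)-2-[4-(benzyloxy)phenyl]ethenyl}benzene-1,3-diol (4'-O-benzylresveratrol)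
Conditions: Pd(OAc)2 (2 mol %), Bu4NCl, NaHCO3, DMF, 80 °C
Reagents that add atoms: none
Why: Mizoroki–Heck reaction, in which syn-insertion and syn-β-hydride elimination give the E-stilbene and the mild bicarbonate base tolerates the free phenols.

Step 17
Reactants: 26 (1S)-bromohydrin; 29 4'-O-benzylresveratrol
Product: 31 {(1S)-1-[4-(benzyloxy)phenyl]-2-bromo-2-Q-ethoxy}(3-{(E)-2-[4-(benzyloxy)phenyl]ethenyl}-5-hydroxyphenoxy)di(propan-2-yl)silane, via chlorosilyl ether 30 (not isolated)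
Conditions: iPr2SiCl2 (5 equiv), imidazole, CH2Cl2, 0 °C; excess silane removed in vacuo; then 29 (3 equiv), imidazole, DMF, rt
Reagents that add atoms: dichlorodi(propan-2-yl)silane, CC(C)[Si](Cl)(Cl)C(C)C
Why: Temporary silicon tether by two successive O-silylations (excess dichlorosilane on the secondary alcohol, then one phenol of the symmetrical resorcinol used in excess), which touches no stereocenter and leaves the hindered benzylic bromide intact.

Step 18
Reactants: 31 silicon-tethered bromide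
Product: 33 (2R,3S,4R,5S)-2,5-bis[4-(benzyloxy)phenyl]-4-(3,5-dihydroxyphenyl)-3-Q-oxolane (oxolane numbered as in the plan), via bromosilyl ether 32 (not isolated)
Conditions: fac-Ir(ppy)3 (2 mol %), degassed MeCN/CH2Cl2 (0.002 M), blue LEDs (450 nm), rt; then HF·pyridine, THF, 0 °C
Reagents that add atoms: none
Why: Proposed new method: excited fac-Ir(ppy)3 should reduce the benzylic C–Br bond to a planar benzylic radical at the future oxolane C3, which adds through the tether to the alkene carbon next to the resorcinol ring (C3–C4 bond, temporary nine-membered ring, 9-exo-trig); the resulting 4-benzyloxybenzyl radical is oxidized by the tetravalent iridium to a cation that the silyl ether oxygen on C2 captures in a 5-exo closure (O1–C5 bond) with transfer of silicon to bromide, so the cascade is redox-neutral and catalytic. The closest known reaction types are photoredox atom-transfer radical addition of benzylic bromides to styrenes with radical–polar crossover and oxygen capture, and temporary-silicon-tethered radical cyclization. C3 is controlled by the C2 stereocenter: allylic 1,3-strain holds the C2–H bond in the plane of the benzylic radical and the tether delivers the alkene from the face that carries the oxygen, anti to the aryl group on C2, which gives the 2,3-trans relation. C4 is controlled by the tether, which keeps the resorcinol ring gauche to C2 so that only the transition state with the small C4–H between the two large groups on C3 is open, which gives the 3,4-cis relation; C5 is set when the planar cation closes with its aryl group trans to that on C4, which is also the thermodynamically preferred arrangement. The step needs attack at the alkene carbon next to the resorcinol ring (smaller ring, and it leaves the more easily oxidized 4-alkoxybenzyl radical), ring closure rather than intermolecular addition (high dilution, with degenerate bromine transfer keeping the uncyclized radical in reserve) and indifference to alkene geometry (C5 stays planar until the last bond forms, so sensitized E/Z isomerization is harmless).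

Step 19
Reactants: 33 octabenzyl oxolane
Product: 34 (2S,3S)-3-[(2R,3R)-3-(3,5-dihydroxyphenyl)-7-hydroxy-2-(4-hydroxyphenyl)-2,3-dihydro-1-benzofuran-5-yl]-4-[(2R,3S,4R,5S)-4-(3,5-dihydroxyphenyl)-2,5-bis(4-hydroxyphenyl)oxolan-3-yl]-2-(4-hydroxyphenyl)-2,3-dihydro-1-benzofuran-6-ol
Conditions: H2 (1 atm), Pd/C (10 wt % Pd), EtOAc/MeOH, rt
Reagents that add atoms: none
Why: Catalytic hydrogenolysis should cleave the eight aryl benzyl ethers much faster than the ring benzylic C–O bonds of the dihydrobenzofurans and the oxolane under neutral conditions, so no stereocenter is affected.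

**Compound list**
1 | 5-bromo-2,3-dihydroxybenzaldehyde | O=Cc1cc(Br)cc(O)c1O | starting material
2 | 3-(benzyloxy)-5-bromo-2-hydroxybenzaldehyde | O=Cc1cc(Br)cc(OCc2ccccc2)c1O | intermediate
3 | 1-(benzyloxy)-4-(chloromethyl)benzene | ClCc1ccc(OCc2ccccc2)cc1 | starting material
4 | 3-(benzyloxy)-2-{[4-(benzyloxy)phenyl]methoxy}-5-bromobenzaldehyde | O=Cc1cc(Br)cc(OCc2ccccc2)c1OCc1ccc(OCc2ccccc2)cc1 | intermediate
5 | 1,3-bis(benzyloxy)-5-bromobenzene | Brc1cc(OCc2ccccc2)cc(OCc2ccccc2)c1 | starting material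
6 | [3,5-bis(benzyloxy)phenyl]magnesium bromide | Br[Mg]c1cc(OCc2ccccc2)cc(OCc2ccccc2)c1 | intermediate
7 | bromomagnesium [3,5-bis(benzyloxy)phenyl](3-(benzyloxy)-2-{[4-(benzyloxy)phenyl]methoxy}-5-bromophenyl)methanolate (racemic) | Br[Mg]OC(c1cc(OCc2ccccc2)cc(OCc2ccccc2)c1)c1cc(Br)cc(OCc2ccccc2)c1OCc1ccc(OCc2ccccc2)cc1 | intermediate
8 | [3,5-bis(benzyloxy)phenyl](3-(benzyloxy)-2-{[4-(benzyloxy)phenyl]methoxy}-5-bromophenyl)methanone | O=C(c1cc(OCc2ccccc2)cc(OCc2ccccc2)c1)c1cc(Br)cc(OCc2ccccc2)c1OCc1ccc(OCc2ccccc2)cc1 | intermediate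
9 | hydrazone of 8 (E/Z mixture) | NN=C(c1cc(OCc2ccccc2)cc(OCc2ccccc2)c1)c1cc(Br)cc(OCc2ccccc2)c1OCc1ccc(OCc2ccccc2)cc1 | intermediate
10 | 1-(benzyloxy)-2-{[4-(benzyloxy)phenyl]methoxy}-3-{[3,5-bis(benzyloxy)phenyl](diazo)methyl}-5-bromobenzene | [N-]=[N+]=C(c1cc(OCc2ccccc2)cc(OCc2ccccc2)c1)c1cc(Br)cc(OCc2ccccc2)c1OCc1ccc(OCc2ccccc2)cc1 | intermediate
11 | (2S,3R)-7-(benzyloxy)-2-[4-(benzyloxy)phenyl]-3-[3,5-bis(benzyloxy)phenyl]-5-bromo-2,3-dihydro-1-benzofuran (cis) | Brc2cc(OCc6ccccc6)c3c(c2)[C@@H](c2cc(OCc6ccccc6)cc(OCc6ccccc6)c2)[C@@H](c2ccc(OCc6ccccc6)cc2)O3 | intermediate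
12 | 2,4-bis(benzyloxy)-6-bromobenzaldehyde | O=Cc1c(Br)cc(OCc2ccccc2)cc1OCc1ccccc1 | intermediate
13 | 4-(benzyloxy)-2-bromo-6-hydroxybenzaldehyde | O=Cc1c(Br)cc(OCc2ccccc2)cc1O | intermediate
14 | 4-(benzyloxy)-2-{[4-(benzyloxy)phenyl]methoxy}-6-bromobenzaldehyde | O=Cc1c(Br)cc(OCc2ccccc2)cc1OCc1ccc(OCc2ccccc2)cc1 | intermediate
15 | {(2S,3R)-7-(benzyloxy)-2-[4-(benzyloxy)phenyl]-3-[3,5-bis(benzyloxy)phenyl]-2,3-dihydro-1-benzofuran-5-yl}magnesium bromide | Br[Mg]c2cc(OCc6ccccc6)c3c(c2)[C@@H](c2cc(OCc6ccccc6)cc(OCc6ccccc6)c2)[C@@H](c2ccc(OCc6ccccc6)cc2)O3 | intermediate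
16 | bromomagnesium alkoxide of the diarylmethanol from 15 and 14 (both carbinol epimers) | Br[Mg]OC(c1c(Br)cc(OCc6ccccc6)cc1OCc7ccc(OCc6ccccc6)cc7)c2cc(OCc6ccccc6)c3c(c2)[C@@H](c2cc(OCc6ccccc6)cc(OCc6ccccc6)c2)[C@@H](c2ccc(OCc6ccccc6)cc2)O3 | intermediate
17 | (4-(benzyloxy)-2-{[4-(benzyloxy)phenyl]methoxy}-6-bromophenyl){(2S,3R)-7-(benzyloxy)-2-[4-(benzyloxy)phenyl]-3-[3,5-bis(benzyloxy)phenyl]-2,3-dihydro-1-benzofuran-5-yl}methanone | O=C(c1c(Br)cc(OCc6ccccc6)cc1OCc7ccc(OCc6ccccc6)cc7)c2cc(OCc6ccccc6)c3c(c2)[C@@H](c2cc(OCc6ccccc6)cc(OCc6ccccc6)c2)[C@@H](c2ccc(OCc6ccccc6)cc2)O3 | intermediate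
18 | hydrazone of 17 (E/Z mixture) | NN=C(c1c(Br)cc(OCc6ccccc6)cc1OCc7ccc(OCc6ccccc6)cc7)c2cc(OCc6ccccc6)c3c(c2)[C@@H](c2cc(OCc6ccccc6)cc(OCc6ccccc6)c2)[C@@H](c2ccc(OCc6ccccc6)cc2)O3 | intermediate
19 | diaryldiazomethane from 18 | [N-]=[N+]=C(c1c(Br)cc(OCc6ccccc6)cc1OCc7ccc(OCc6ccccc6)cc7)c2cc(OCc6ccccc6)c3c(c2)[C@@H](c2cc(OCc6ccccc6)cc(OCc6ccccc6)c2)[C@@H](c2ccc(OCc6ccccc6)cc2)O3 | intermediate
20 | (2R,3S)-6-(benzyloxy)-2-[4-(benzyloxy)phenyl]-4-bromo-3-{(2S,3R)-7-(benzyloxy)-2-[4-(benzyloxy)phenyl]-3-[3,5-bis(benzyloxy)phenyl]-2,3-dihydro-1-benzofuran-5-yl}-2,3-dihydro-1-benzofuran (cis,cis) | O(Cc6ccccc6)c1ccc([C@@H]2Oc3cc(OCc6ccccc6)cc(Br)c3[C@@H]2c2cc(OCc6ccccc6)c3c(c2)[C@@H](c2cc(OCc6ccccc6)cc(OCc6ccccc6)c2)[C@@H](c2ccc(OCc6ccccc6)cc2)O3)cc1 | intermediate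
21 | Q–Br, (2S,3S)-6-(benzyloxy)-2-[4-(benzyloxy)phenyl]-4-bromo-3-{(2R,3R)-7-(benzyloxy)-2-[4-(benzyloxy)phenyl]-3-[3,5-bis(benzyloxy)phenyl]-2,3-dihydro-1-benzofuran-5-yl}-2,3-dihydro-1-benzofuran (trans,trans) | O(Cc6ccccc6)c1ccc([C@H]2Oc3cc(OCc6ccccc6)cc(Br)c3[C@@H]2c2cc(OCc6ccccc6)c3c(c2)[C@@H](c2cc(OCc6ccccc6)cc(OCc6ccccc6)c2)[C@H](c2ccc(OCc6ccccc6)cc2)O3)cc1 | intermediate
22 | 1-[4-(benzyloxy)phenyl]ethan-1-one | CC(=O)c1ccc(OCc2ccccc2)cc1 | starting material
23 | 1-[4-(benzyloxy)phenyl]-2-Q-ethan-1-one | O(Cc6ccccc6)c1ccc([C@H]2Oc3cc(OCc6ccccc6)cc(CC(=O)c4ccc(OCc6ccccc6)cc4)c3[C@@H]2c2cc(OCc6ccccc6)c3c(c2)[C@@H](c2cc(OCc6ccccc6)cc(OCc6ccccc6)c2)[C@H](c2ccc(OCc6ccccc6)cc2)O3)cc1 | intermediate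
24 | lithium enolate of 23 | O(Cc6ccccc6)c1ccc([C@H]2Oc3cc(OCc6ccccc6)cc(C=C(O[Li])c4ccc(OCc6ccccc6)cc4)c3[C@@H]2c2cc(OCc6ccccc6)c3c(c2)[C@@H](c2cc(OCc6ccccc6)cc(OCc6ccccc6)c2)[C@H](c2ccc(OCc6ccccc6)cc2)O3)cc1 | intermediate
25 | 1-[4-(benzyloxy)phenyl]-2-bromo-2-Q-ethan-1-one (both epimers at C2 of the chain) | O(Cc6ccccc6)c1ccc([C@H]2Oc3cc(OCc6ccccc6)cc(C(Br)C(=O)c4ccc(OCc6ccccc6)cc4)c3[C@@H]2c2cc(OCc6ccccc6)c3c(c2)[C@@H](c2cc(OCc6ccccc6)cc(OCc6ccccc6)c2)[C@H](c2ccc(OCc6ccccc6)cc2)O3)cc1 | intermediate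
26 | (1S)-1-[4-(benzyloxy)phenyl]-2-bromo-2-Q-ethan-1-ol (both epimers at the bromine-bearing carbon) | O(Cc6ccccc6)c1ccc([C@H]2Oc3cc(OCc6ccccc6)cc(C(Br)[C@@H](O)c4ccc(OCc6ccccc6)cc4)c3[C@@H]2c2cc(OCc6ccccc6)c3c(c2)[C@@H](c2cc(OCc6ccccc6)cc(OCc6ccccc6)c2)[C@H](c2ccc(OCc6ccccc6)cc2)O3)cc1 | intermediate
27 | 5-iodobenzene-1,3-diol | Oc1cc(O)cc(I)c1 | starting material
28 | 1-(benzyloxy)-4-ethenylbenzene | C=Cc1ccc(OCc2ccccc2)cc1 | starting material
29 | 5-{(E)-2-[4-(benzyloxy)phenyl]ethenyl}benzene-1,3-diol | Oc1cc(O)cc(/C=C/c2ccc(OCc3ccccc3)cc2)c1 | intermediate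
30 | {(1S)-1-[4-(benzyloxy)phenyl]-2-bromo-2-Q-ethoxy}(chloro)di(propan-2-yl)silane | O(Cc6ccccc6)c1ccc([C@H]2Oc3cc(OCc6ccccc6)cc(C(Br)[C@@H](O[Si](Cl)(C(C)C)C(C)C)c4ccc(OCc6ccccc6)cc4)c3[C@@H]2c2cc(OCc6ccccc6)c3c(c2)[C@@H](c2cc(OCc6ccccc6)cc(OCc6ccccc6)c2)[C@H](c2ccc(OCc6ccccc6)cc2)O3)cc1 | intermediate
31 | {(1S)-1-[4-(benzyloxy)phenyl]-2-bromo-2-Q-ethoxy}(3-{(E)-2-[4-(benzyloxy)phenyl]ethenyl}-5-hydroxyphenoxy)di(propan-2-yl)silane | O(Cc6ccccc6)c1ccc([C@H]2Oc3cc(OCc6ccccc6)cc(C(Br)[C@@H](O[Si](C(C)C)(C(C)C)Oc7cc(O)cc(/C=C/c8ccc(OCc6ccccc6)cc8)c7)c4ccc(OCc6ccccc6)cc4)c3[C@@H]2c2cc(OCc6ccccc6)c3c(c2)[C@@H](c2cc(OCc6ccccc6)cc(OCc6ccccc6)c2)[C@H](c2ccc(OCc6ccccc6)cc2)O3)cc1 | intermediate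
32 | (2R,3S,4R,5S)-2,5-bis[4-(benzyloxy)phenyl]-4-(3-{[bromodi(propan-2-yl)silyl]oxy}-5-hydroxyphenyl)-3-Q-oxolane | O(Cc6ccccc6)c1ccc([C@H]2Oc3cc(OCc6ccccc6)cc([C@@H]4[C@H](c5cc(O[Si](Br)(C(C)C)C(C)C)cc(O)c5)[C@@H](c5ccc(OCc6ccccc6)cc5)O[C@H]4c4ccc(OCc6ccccc6)cc4)c3[C@@H]2c2cc(OCc6ccccc6)c3c(c2)[C@@H](c2cc(OCc6ccccc6)cc(OCc6ccccc6)c2)[C@H](c2ccc(OCc6ccccc6)cc2)O3)cc1 | intermediate
33 | (2R,3S,4R,5S)-2,5-bis[4-(benzyloxy)phenyl]-4-(3,5-dihydroxyphenyl)-3-Q-oxolane | O(Cc6ccccc6)c1ccc([C@H]2Oc3cc(OCc6ccccc6)cc([C@@H]4[C@H](c5cc(O)cc(O)c5)[C@@H](c5ccc(OCc6ccccc6)cc5)O[C@H]4c4ccc(OCc6ccccc6)cc4)c3[C@@H]2c2cc(OCc6ccccc6)c3c(c2)[C@@H](c2cc(OCc6ccccc6)cc(OCc6ccccc6)c2)[C@H](c2ccc(OCc6ccccc6)cc2)O3)cc1 | intermediate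
34 | (2S,3S)-3-[(2R,3R)-3-(3,5-dihydroxyphenyl)-7-hydroxy-2-(4-hydroxyphenyl)-2,3-dihydro-1-benzofuran-5-yl]-4-[(2R,3S,4R,5S)-4-(3,5-dihydroxyphenyl)-2,5-bis(4-hydroxyphenyl)oxolan-3-yl]-2-(4-hydroxyphenyl)-2,3-dihydro-1-benzofuran-6-ol | Oc1ccc([C@H]2Oc3cc(O)cc([C@@H]4[C@H](c5cc(O)cc(O)c5)[C@@H](c5ccc(O)cc5)O[C@H]4c4ccc(O)cc4)c3[C@@H]2c2cc(O)c3c(c2)[C@@H](c2cc(O)cc(O)c2)[C@H](c2ccc(O)cc2)O3)cc1 | target

**Totals**
Total step count: 19. Longest linear sequence: 15 steps (1–5, 9–15, 17–19).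

**Steps most likely to fail**

Step 18 (proposed new method). The nine-membered radical ring closure may be too slow, so that reduction, elimination or oligomerization of the benzylic radical wins, or the relative topicity at C3/C4 may be poorly controlled. The fallback sets out from 21 and uses known chemistry without the tether. Mizoroki–Heck coupling of 21 with 28 (Pd2(dba)3, P(t-Bu)3·HBF4, Cy2NMe, dioxane, 100 °C) would give the heptabenzyl (E)-stilbene Q–CH=CH–C6H4–OBn F1. Debenzylation with BCl3 and pentamethylbenzene at −78 °C, which spares the alkene, would give the free heptaphenol stilbene F2. Biomimetic oxidative cross-coupling of F2 with commercial resveratrol under horseradish peroxidase and H2O2 in aqueous acetone (8–8' coupling of the two phenoxyl radicals, then capture of water by the two quinone methides) would form the tetraaryl oxolane directly. This route gives up stereocontrol at the oxolane, so the required isomer would have to be separated by preparative HPLC; it comes back to the route at 34.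

Step 15. Formate may displace the activated benzylic bromide, or the bulky α-substituent may override the aryl recognition of the catalyst and erode the enantioselectivity at the carbinol. The fallback sets out from 23. α-Hydroxylation of its lithium enolate with 3-phenyl-2-(phenylsulfonyl)oxaziridine would give the α-hydroxy ketone 1-[4-(benzyloxy)phenyl]-2-hydroxy-2-Q-ethan-1-one F3. Dynamic-kinetic asymmetric transfer hydrogenation with the same ruthenium catalyst, a well-precedented reduction of benzoin-type ketones, would give the (1S,2S)-diol F4. The less hindered hydroxyl, next to the 4-benzyloxyphenyl ring, would be silylated with the aryloxy(chloro)silane F5, prepared from 29 and iPr2SiCl2, to give the mono-silyl ether F6. Appel bromination (CBr4, PPh3) of the remaining hindered hydroxyl comes back to the route at 31.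

Step 11. Carbene formation and insertion next to two ortho substituents may be slow, so that azine formation or carbene dimerization takes over; the preceding hydrazone condensation may also stall. The fallback sets out from 13 and from the Grignard reagent 15 made from 11. Addition of 15 (2 equiv) to the free-phenol aldehyde 13 would give the ortho-hydroxybenzhydrol F7. With the sulfonium salt [4-(benzyloxy)benzyl]dimethylsulfonium chloride F8 (from 3 and dimethyl sulfide) and Cs2CO3, the ortho-quinone methide formed in situ should undergo [4+1] annulation with the benzylic sulfur ylide to a 2,3-trans dihydrobenzofuran. This forms as two diastereomers, because the ring already present is enantiopure. The (2S,3S)-trans/(2S,3R)-cis diastereomer F9 would be separated by chromatography and submitted to the conditions of step 12, which comes back to the route at 21.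

**Further compounds**
F1 | step 18 | (E)-1-[4-(benzyloxy)phenyl]-2-Q-ethene | O(Cc6ccccc6)c1ccc([C@H]2Oc3cc(OCc6ccccc6)cc(/C=C/c4ccc(OCc6ccccc6)cc4)c3[C@@H]2c2cc(OCc6ccccc6)c3c(c2)[C@@H](c2cc(OCc6ccccc6)cc(OCc6ccccc6)c2)[C@H](c2ccc(OCc6ccccc6)cc2)O3)cc1
F2 | step 18 | (2S,3S)-3-[(2R,3R)-3-(3,5-dihydroxyphenyl)-7-hydroxy-2-(4-hydroxyphenyl)-2,3-dihydro-1-benzofuran-5-yl]-2-(4-hydroxyphenyl)-4-[(E)-2-(4-hydroxyphenyl)ethenyl]-2,3-dihydro-1-benzofuran-6-ol | Oc1ccc([C@H]2Oc3cc(O)cc(/C=C/c4ccc(O)cc4)c3[C@@H]2c2cc(O)c3c(c2)[C@@H](c2cc(O)cc(O)c2)[C@H](c2ccc(O)cc2)O3)cc1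
F3 | step 15 | 1-[4-(benzyloxy)phenyl]-2-hydroxy-2-Q-ethan-1-one (both epimers) | O(Cc6ccccc6)c1ccc([C@H]2Oc3cc(OCc6ccccc6)cc(C(O)C(=O)c4ccc(OCc6ccccc6)cc4)c3[C@@H]2c2cc(OCc6ccccc6)c3c(c2)[C@@H](c2cc(OCc6ccccc6)cc(OCc6ccccc6)c2)[C@H](c2ccc(OCc6ccccc6)cc2)O3)cc1
F4 | step 15 | (1S,2S)-1-[4-(benzyloxy)phenyl]-2-Q-ethane-1,2-diol | O(Cc6ccccc6)c1ccc([C@H]2Oc3cc(OCc6ccccc6)cc([C@H](O)[C@@H](O)c4ccc(OCc6ccccc6)cc4)c3[C@@H]2c2cc(OCc6ccccc6)c3c(c2)[C@@H](c2cc(OCc6ccccc6)cc(OCc6ccccc6)c2)[C@H](c2ccc(OCc6ccccc6)cc2)O3)cc1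
F5 | step 15 | 3-{(E)-2-[4-(benzyloxy)phenyl]ethenyl}-5-{[chlorodi(propan-2-yl)silyl]oxy}phenol | CC(C)[Si](Cl)(C(C)C)Oc1cc(O)cc(/C=C/c2ccc(OCc3ccccc3)cc2)c1
F6 | step 15 | (1S,2S)-2-[4-(benzyloxy)phenyl]-2-{[(3-{(E)-2-[4-(benzyloxy)phenyl]ethenyl}-5-hydroxyphenoxy)di(propan-2-yl)silyl]oxy}-1-Q-ethan-1-ol | O(Cc6ccccc6)c1ccc([C@H]2Oc3cc(OCc6ccccc6)cc([C@H](O)[C@@H](O[Si](C(C)C)(C(C)C)Oc7cc(O)cc(/C=C/c8ccc(OCc6ccccc6)cc8)c7)c4ccc(OCc6ccccc6)cc4)c3[C@@H]2c2cc(OCc6ccccc6)c3c(c2)[C@@H](c2cc(OCc6ccccc6)cc(OCc6ccccc6)c2)[C@H](c2ccc(OCc6ccccc6)cc2)O3)cc1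
F7 | step 11 | 5-(benzyloxy)-3-bromo-2-[{(2S,3R)-7-(benzyloxy)-2-[4-(benzyloxy)phenyl]-3-[3,5-bis(benzyloxy)phenyl]-2,3-dihydro-1-benzofuran-5-yl}(hydroxy)methyl]phenol (both carbinol epimers) | OC(c1c(Br)cc(OCc6ccccc6)cc1O)c2cc(OCc6ccccc6)c3c(c2)[C@@H](c2cc(OCc6ccccc6)cc(OCc6ccccc6)c2)[C@@H](c2ccc(OCc6ccccc6)cc2)O3
F8 | step 11 | [4-(benzyloxy)benzyl]dimethylsulfonium chloride | C[S+](C)Cc1ccc(OCc2ccccc2)cc1.[Cl-]
F9 | step 11 | (2S,3S)-6-(benzyloxy)-2-[4-(benzyloxy)phenyl]-4-bromo-3-{(2S,3R)-7-(benzyloxy)-2-[4-(benzyloxy)phenyl]-3-[3,5-bis(benzyloxy)phenyl]-2,3-dihydro-1-benzofuran-5-yl}-2,3-dihydro-1-benzofuran (trans in the new ring, cis in the old) | O(Cc6ccccc6)c1ccc([C@H]2Oc3cc(OCc6ccccc6)cc(Br)c3[C@@H]2c2cc(OCc6ccccc6)c3c(c2)[C@@H](c2cc(OCc6ccccc6)cc(OCc6ccccc6)c2)[C@@H](c2ccc(OCc6ccccc6)cc2)O3)cc1
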